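**Retrosynthetic overview**

1. Target ⇐ C1,C3-diol (both angelates last) ⇐ ring-A enone (C10 methyl by cuprate addition; ring A = C5–C10–C9–C8–C7–C6 by aldol condensation of a C8 methyl ketone onto a C10 aldehyde).
2. Seven-membered ring C1–C2–C3–C4–C5–C6–C11 ⇐ five-membered ring C3–C4–C5–C6–C11 of a bicyclo[2.1.1]hexan-2-one by two-carbon ring expansion: a 2-ethoxyvinyl anion adds to C3=O, the C3–C11 bond breaks (retro-aldol), and C11 re-closes on C1 (7-endo Michael addition–elimination), inserting C2 and C1.
3. Enabling feature: the non-enolisable C3 ketone lies between bridgehead C4 and C11, and C11 is also the α-carbon of a temporary δ-lactone ring C11–C15(=O)–O–C8–C7–C6; the strained C3–C11 bond can leave as a lactone enolate, and the lactone keeps C15 on the C7 side so C11 re-forms with its configuration.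
4. Cyclobutane C4–C5–C6–C7 ⇐ crossed [2+2] photocycloaddition of a lactone-tethered hexa-1,5-dien-3-one ⇐ C-acylation of a 3,6-dihydro-2H-pyran-2-one ⇐ ring-closing metathesis of an ester of (S)-but-3-en-2-ol, whose carbinol centre (C8, later a ketone) is the only source of chirality.
5. Ring order: temporary δ-lactone; cyclobutane together with the five-membered ring; seven-membered ring by expansion (lactone later cut to C15H2OAc and the C8 acetyl); cyclohexanone.

Key step: step 7

Locants used throughout: seven-membered ring C1(O)–C2–C3(O)–C4–C5–C6–C11; cyclobutane C4–C5–C6–C7; ring A C5–C10–C9–C8(=O)–C7–C6; C12 = CH3 on C4, C13 = CH3 on C10, C14 = CH3 on C11, C15 = CH2OAc carbon on C11. Before ring A is closed, C9 is the methyl group on C8 and C10 is the acetal or formyl carbon on C5.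

Assumption: the photocycloaddition should give both C5 epimers; the compounds from the photoadduct to the keto aldehyde are carried as this mixture and drawn without configuration at C5, which becomes epimerisable and converges in step 14.

**Route**

Step 1
Reactants: 1 2,2-dimethoxyacetaldehyde; 2 ethyl 2-(triphenylphosphoranylidene)propanoate
Product: 3 ethyl (E)-4,4-dimethoxy-2-methylbut-2-enoate
Conditions: CH2Cl2, 25 °C (1 used as its commercial aqueous solution)
Reagents that add atoms: none
Why: Wittig olefination with a stabilised ylide, which should give the (E)-trisubstituted enoate.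

Step 2
Reactants: 3 ethyl (E)-4,4-dimethoxy-2-methylbut-2-enoate
Product: 4 (E)-4,4-dimethoxy-2-methylbut-2-enoic acid
Conditions: LiOH, THF/H2O, 25 °C; then 1 M HCl to pH 4, 0 °C
Reagents that add atoms: lithium hydroxide ([Li+].[OH-])
Why: Ester saponification; the cold, only mildly acidic work-up should keep the dimethyl acetal.

Step 3
Reactants: 5 (S)-but-3-en-2-ol; 6 2-methylbut-3-enoic acid
Product: 7 (S)-but-3-en-2-yl 2-methylbut-3-enoate
Conditions: DCC, DMAP (5 mol%), CH2Cl2, 0 °C
Reagents that add atoms: none
Why: Steglich esterification, which does not break the C–O bond of the carbinol centre; the α-centre of the acid part does not matter because it is enolised in step 5.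

Step 4
Reactants: 7 (S)-but-3-en-2-yl 2-methylbut-3-enoate
Product: 8 (6S)-3,6-dimethyl-3,6-dihydro-2H-pyran-2-one
Conditions: second-generation Grubbs catalyst (H2IMes)(PCy3)Cl2Ru=CHPh (2 mol%), CH2Cl2 (0.02 M), 40 °C
Reagents that add atoms: none
Why: Ring-closing metathesis of two monosubstituted alkenes to the six-membered β,γ-unsaturated lactone with loss of ethene.

Step 5
Reactants: 8 (6S)-3,6-dimethyl-3,6-dihydro-2H-pyran-2-one; 4 (E)-4,4-dimethoxy-2-methylbut-2-enoic acid
Product: 11 (3R,6S)-3-[(E)-4,4-dimethoxy-2-methylbut-2-enoyl]-3,6-dimethyl-3,6-dihydro-2H-pyran-2-one, via acid chloride 9 (not isolated), via lithium dienolate 10 (not isolated)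
Conditions: 4, 1-chloro-N,N,2-trimethylprop-1-en-1-amine, CH2Cl2, 0 °C; separately 8, LiN(i-Pr)2, THF, −78 °C; then add 9, −78 °C
Reagents that add atoms: none
Why: C-acylation of the lithium dienolate at its α-carbon (crossed Claisen type); the acyl chloride should enter anti to the C8 methyl group across the nearly planar 2-oxido-2H-pyran ring (1,4-induction as in bislactim ether alkylations), which sets the quaternary centre C11 with its methyl cis to the C8 methyl, and at −78 °C acylation should be faster than eliminative opening of the dienolate.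

Step 6
Reactants: 11 (3R,6S)-acyl lactone
Product: 12 bicyclo[2.1.1]hexanone lactone
Conditions: hν (350 nm, Pyrex), degassed acetone (0.01 M), 20 °C
Reagents that add atoms: none
Why: Intramolecular enone–alkene [2+2] photocycloaddition of a hexa-1,5-dien-3-one, which closes in the crossed sense by the rule of five (C5–C6 first, to a five-membered ring, then C4–C7) as the parent dienones do on the way to bicyclo[2.1.1]hexan-2-ones; the one-atom tether C3 forces both new bonds onto the acyl face of the lactone alkene, so C11 alone fixes C4, C6 and C7, while C5 should form as both epimers.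

Step 7
Reactants: 12 bicyclo[2.1.1]hexanone lactone
Product: 15 ring-expanded enone lactone, via lithium alkoxide 13 (not isolated), via ring-opened lithium enolate 14 (not isolated)
Conditions: (Z)-BrCH=CHOEt, t-BuLi (2 equiv), THF, −78 °C; add 12, −78 °C; then HMPA, −78 to 25 °C; H2O
Reagents that add atoms: (Z)-1-bromo-2-ethoxyethene (Br/C=C\OCC), used as (Z)-2-ethoxyvinyllithium ([Li]/C=C\OCC)
Why: Proposed new method: the vinyllithium adds to the strained, non-enolisable C3 ketone; the alkoxide 13 then fragments by retro-aldol cleavage of the C3–C11 bond, which releases the strain of the bicyclo[2.1.1]hexane and gives the lactone enolate 14 next to a β-ethoxy enone, and C11 re-adds to C1 with loss of ethoxide (Michael addition–elimination), so that C2 and C1 are inserted between C3 and C11. The closest known reaction types are the alkoxide-accelerated 1,3-shift of 1-vinylcycloalkanols (two-carbon ring expansion) and the retro-Claisen or retro-Dieckmann/Michael cascades of cyclic β-keto esters. The seven-membered ring closes in the 7-endo-trig mode. No new stereocentre remains: C11 is re-formed, and the lactone ring, which ties C15 to C7, leaves only the face towards C4 open, so its configuration is retained. The step needs addition to the ketone and not to the lactone carbonyl, which the ring strain of the ketone and the quaternary α-carbon of the lactone should secure, and cleavage of C3–C11 and not of C3–C4, which is secured because only C11 can leave as a stabilised enolate; 1,2-re-addition of 14 to C3 only returns 13, so the conjugate pathway is the exit.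

Step 8
Reactants: 15 ring-expanded enone lactone
Product: 17 C1-hydroxy C3-ketone lactone, via pinacol boronate 16 (not isolated)
Conditions: B2pin2, CuCl (5 mol%), DPEphos (5 mol%), NaOt-Bu (10 mol%), MeOH (2 equiv), THF, 25 °C; then H2O2, pH 7 phosphate buffer, 0 °C
Reagents that add atoms: hydrogen peroxide (OO)
Why: Copper-catalysed conjugate borylation of the enone and oxidation of the C–B bond with retention; the copper boryl should add to C1 on the face of the C14 methyl group, anti to the lactone bridge that covers the other face, which sets C1.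

Step 9
Reactants: 17 C1-hydroxy C3-ketone lactone
Product: 18 1,3-anti diol lactone
Conditions: Me4NBH(OAc)3, MeCN/AcOH, −30 °C
Reagents that add atoms: none
Why: Hydroxyl-directed reduction (Evans–Saksena type): the borohydride bound to the C1 oxygen delivers hydride to C3 on the face of the C1–O bond, which gives the 1,3-anti diol and sets C3, while the lactone is not reduced.

Step 10
Reactants: 18 1,3-anti diol lactone
Product: 19 bis(TBS ether) lactone
Conditions: TBSOTf, 2,6-lutidine, CH2Cl2, 0 to 25 °C
Reagents that add atoms: tert-butyldimethylsilyl trifluoromethanesulfonate (CC(C)(C)[Si](C)(C)OS(=O)(=O)C(F)(F)F)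
Why: Silyl ether formation with the silyl triflate, which is reactive enough for two hindered secondary alcohols; no stereocentre is touched.

Step 11
Reactants: 19 bis(TBS ether) lactone
Product: 20 C15,C8-diol
Conditions: LiAlH4, THF, 0 °C
Reagents that add atoms: none
Why: Hydride reduction of the lactone to the diol opens the temporary ring (C15 becomes the CH2OH group on C11, C8 returns as a secondary carbinol); the acetal and the silyl ethers are inert.

Step 12
Reactants: 20 C15,C8-diol
Product: 21 C15 acetate
Conditions: AcCl, 2,4,6-collidine, CH2Cl2, −78 °C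
Reagents that add atoms: acetyl chloride (CC(Cl)=O)
Why: Selective acetylation of the primary alcohol over the secondary one (acid chloride with collidine at low temperature).

Step 13
Reactants: 21 C15 acetate
Product: 22 C8 methyl ketone
Conditions: Dess–Martin periodinane, CH2Cl2, 25 °C
Reagents that add atoms: none
Why: Alcohol oxidation to the methyl ketone, which removes the auxiliary C8 stereocentre.

Step 14
Reactants: 22 C8 methyl ketone
Product: 25 ring-A enone, via keto aldehyde 23 (not isolated), via aldol 24 (not isolated)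
Conditions: PPTS, acetone/H2O, 50 °C; then pyrrolidine (0.2 equiv), AcOH (0.2 equiv), toluene, 60 °C
Reagents that add atoms: water (O)
Why: Acetal hydrolysis, then amine-catalysed intramolecular aldol condensation (6-enolexo closure of ring A); C5 and C7 are now both α to a carbonyl group and epimerise through enamine and enol forms, and only the isomer with the formyl and acetyl arms on the face away from the seven-membered ring can close and dehydrate, so both centres end in the configuration of the target.

Step 15
Reactants: 25 ring-A enone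
Product: 26 C10-methyl ketone bis(TBS ether)
Conditions: CuI, MeLi (2 equiv), Et2O, 0 °C; then 25, −78 to −30 °C; aq. NH4Cl
Reagents that add atoms: methyllithium (C[Li]), used as Me2CuLi
Why: Conjugate addition of the Gilman reagent; methyl enters C10 on the face anti to the C12 methyl group of the C4 bridge, as cuprates add to apoverbenone anti to its dimethyl bridge, which sets C10.

Step 16
Reactants: 26 C10-methyl ketone bis(TBS ether)
Product: 27 C1,C3-diol
Conditions: HF·pyridine, pyridine, THF, 0 to 25 °C
Reagents that add atoms: none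
Why: Fluoride-mediated desilylation under buffered conditions that should leave the acetate and the ketone alone.

Step 17
Reactants: 27 C1,C3-diol
Product: 28 target CNP0233066.1
Conditions: angelic acid, 2,4,6-trichlorobenzoyl chloride, Et3N, toluene, 25 °C; then 27, 80 °C
Reagents that add atoms: angelic acid (C/C=C(/C)C(=O)O)
Why: Yamaguchi-type esterification through the mixed anhydride, the usual way to put angelates on hindered secondary alcohols without Z to E isomerisation; no stereocentre is touched.

**Compound list**

1 | 2,2-dimethoxyacetaldehyde | COC(OC)C=O | starting material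
2 | ethyl 2-(triphenylphosphoranylidene)propanoate | CCOC(=O)C(C)=P(c1ccccc1)(c1ccccc1)c1ccccc1 | starting material
3 | ethyl (E)-4,4-dimethoxy-2-methylbut-2-enoate | CCOC(=O)/C(C)=C/C(OC)OC | intermediate
4 | (E)-4,4-dimethoxy-2-methylbut-2-enoic acid | OC(=O)/C(C)=C/C(OC)OC | intermediate
5 | (S)-but-3-en-2-ol | C[C@H](O)C=C | starting material
6 | 2-methylbut-3-enoic acid (racemic) | CC(C=C)C(=O)O | starting material
7 | (S)-but-3-en-2-yl 2-methylbut-3-enoate (both epimers at the acyl α-carbon) | C=CC(C)C(=O)O[C@@H](C)C=C | intermediate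
8 | (6S)-3,6-dimethyl-3,6-dihydro-2H-pyran-2-one (both C3 epimers) | CC1C=C[C@H](C)OC1=O | intermediate
9 | (E)-4,4-dimethoxy-2-methylbut-2-enoyl chloride | ClC(=O)/C(C)=C/C(OC)OC | intermediate
10 | lithium dienolate of 8 (lithium (6S)-3,6-dimethyl-6H-pyran-2-olate) | [Li]OC1=C(C)C=C[C@H](C)O1 | intermediate
11 | (3R,6S)-3-[(E)-4,4-dimethoxy-2-methylbut-2-enoyl]-3,6-dimethyl-3,6-dihydro-2H-pyran-2-one (ring C3 = C11, ring C6 = C8; the two methyl groups cis) | COC(OC)/C=C(\C)C(=O)[C@@]1(C)C=C[C@H](C)OC1=O | intermediate
12 | bicyclo[2.1.1]hexanone lactone: C3 ketone bridged C4(CH3)···C11, cyclobutane C4–C5–C6–C7, δ-lactone C11–C15(=O)–O–C8H(CH3)–C7 fused across C11–C6–C7, C14 methyl on C11, CH(OMe)2 on C5 (both C5 epimers) | O=C1[C@]2(C)C(C(OC)OC)[C@H]3[C@@H]2[C@H](C)OC(=O)[C@@]13C | intermediate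
13 | lithium alkoxide from addition of the (Z)-2-ethoxyvinyl group to C3 of 12 | [Li]OC1(/C=C\OCC)[C@]2(C)C(C(OC)OC)[C@H]3[C@@H]2[C@H](C)OC(=O)[C@@]13C | intermediate
14 | ring-opened lithium lactone enolate: cyclobutane with (Z)-3-ethoxyacryloyl and methyl on C4, lactone enolate C11=C15(OLi) attached at C6 | CCO/C=C\C(=O)[C@]1(C)C(C(OC)OC)[C@H]2[C@@H]1[C@H](C)OC(O[Li])=C2C | intermediate
15 | ring-expanded enone lactone: bicyclo[4.1.1]oct-3-en-2-one core (C3=O, C2=C1, seven-membered ring C1–C2–C3–C4–C5–C6–C11) with the δ-lactone C11–C15(=O)–O–C8H(CH3)–C7 | C1=CC(=O)[C@]2(C)C(C(OC)OC)[C@H]3[C@@H]2[C@H](C)OC(=O)[C@@]13C | intermediate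
16 | C1 pinacol boronate of the C3 ketone lactone | CC1(C)OB([C@@H]2CC(=O)[C@]3(C)C(C(OC)OC)[C@H]4[C@@H]3[C@H](C)OC(=O)[C@@]24C)OC1(C)C | intermediate
17 | C1-hydroxy C3-ketone lactone (C1–OH cis to the C14 methyl) | O[C@@H]1CC(=O)[C@]2(C)C(C(OC)OC)[C@H]3[C@@H]2[C@H](C)OC(=O)[C@@]13C | intermediate
18 | 1,3-anti diol lactone (C1–OH and C3–OH trans) | O[C@@H]1C[C@@H](O)[C@]2(C)C(C(OC)OC)[C@H]3[C@@H]2[C@H](C)OC(=O)[C@@]13C | intermediate
19 | bis(TBS ether) of 18 | CC(C)(C)[Si](C)(C)O[C@@H]1C[C@@H](O[Si](C)(C)C(C)(C)C)[C@]2(C)C(C(OC)OC)[C@H]3[C@@H]2[C@H](C)OC(=O)[C@@]13C | intermediate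
20 | diol: C15H2OH on C11 and (S)-CH(OH)CH3 on C7; C1 and C3 as TBS ethers | CC(C)(C)[Si](C)(C)O[C@@H]1C[C@@H](O[Si](C)(C)C(C)(C)C)[C@]2(C)C(C(OC)OC)[C@@H]([C@@H]2[C@H](C)O)[C@@]1(C)CO | intermediate
21 | C15 acetate of 20 (C8–OH free) | CC(C)(C)[Si](C)(C)O[C@@H]1C[C@@H](O[Si](C)(C)C(C)(C)C)[C@]2(C)C(C(OC)OC)[C@@H]([C@@H]2[C@H](C)O)[C@@]1(C)COC(C)=O | intermediate
22 | C8 methyl ketone (acetyl on C7, acetal on C5) | CC(C)(C)[Si](C)(C)O[C@@H]1C[C@@H](O[Si](C)(C)C(C)(C)C)[C@]2(C)C(C(OC)OC)[C@@H]([C@@H]2C(C)=O)[C@@]1(C)COC(C)=O | intermediate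
23 | keto aldehyde (acetyl on C7, formyl on C5) | CC(C)(C)[Si](C)(C)O[C@@H]1C[C@@H](O[Si](C)(C)C(C)(C)C)[C@]2(C)C(C=O)[C@@H]([C@@H]2C(C)=O)[C@@]1(C)COC(C)=O | intermediate
24 | aldol: ring A closed, C8 ketone, C10 carbinol (either C10 epimer) | CC(C)(C)[Si](C)(C)O[C@@H]1C[C@@H](O[Si](C)(C)C(C)(C)C)[C@]2(C)[C@@H]3[C@@H]([C@H]2C(=O)CC3O)[C@@]1(C)COC(C)=O | intermediate
25 | ring-A enone (C8=O, C9=C10) | CC(C)(C)[Si](C)(C)O[C@@H]1C[C@@H](O[Si](C)(C)C(C)(C)C)[C@]2(C)[C@@H]3[C@@H]([C@H]2C(=O)C=C3)[C@@]1(C)COC(C)=O | intermediate
26 | C10-methyl ketone, bis(TBS ether) | CC(C)(C)[Si](C)(C)O[C@@H]1C[C@@H](O[Si](C)(C)C(C)(C)C)[C@]2(C)[C@@H]3[C@@H]([C@H]2C(=O)C[C@H]3C)[C@@]1(C)COC(C)=O | intermediate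
27 | C1,C3-diol with C15 acetate and C8 ketone | O[C@@H]1C[C@@H](O)[C@]2(C)[C@@H]3[C@@H]([C@H]2C(=O)C[C@H]3C)[C@@]1(C)COC(C)=O | intermediate
28 | target CNP0233066.1: (1R,3R,4R,5S,6S,7R,10R,11S) in the locants above; C1 and C3 (Z)-2-methylbut-2-enoates, C15 acetate, C8 ketone | C/C=C(/C)C(=O)O[C@@H]1C[C@@H](OC(=O)/C(C)=C\C)[C@]2(C)[C@@H]3[C@@H]([C@H]2C(=O)C[C@H]3C)[C@@]1(C)COC(C)=O | target

**Step count and risks**

Total step count: 17. Longest linear sequence: 15 (steps 3–17; the branch through steps 1 and 2 joins at step 5 and is equally long).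

Three steps most likely to fail:

Step 7 (Proposed new method). What may go wrong: the alkoxide 13 may not fragment at a useful rate, or the enolate 14 may be quenched by proton transfer or react through oxygen before it reaches C1. Fallback with known reactions, from 12 back to 15: the 1,2-addition is run alone (same vinyllithium, THF, −78 °C, quenched cold with AcOH) and gives the tertiary allylic alcohol F1. A catalytic amount of KN(SiMe3)2 in THF at 0 °C then effects the retro-aldol opening of this strained β-hydroxy lactone and, after proton transfer, gives the ring-opened 3-ethoxyacryloyl lactone F2. F2 is deprotonated at C11 (KN(SiMe3)2, 18-crown-6, THF, −78 to 0 °C) and closes by intramolecular Michael addition–elimination to 15. This replaces the one-flask 1,3-shift by a ring-opening and ring-closing sequence of three known reaction types (organolithium addition, retro-aldol, addition–elimination of an ester enolate to a β-alkoxy enone), each open to separate optimisation.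

Step 5. What may go wrong: eliminative ring opening of the dienolate 10 (E1cB loss of the allylic ring oxygen to a dienoate) before acylation, or poor facial selectivity of the acylation. Fallback from 7 back to 11: the acyclic ester 7 is deprotonated (LiN(i-Pr)2, THF, −78 °C; its dienolate has no allylic leaving group) and C-acylated with 9 to give the acyclic β-keto ester F3 as both C11 epimers. Ring-closing metathesis (second-generation Grubbs catalyst (H2IMes)(PCy3)Cl2Ru=CHPh, CH2Cl2, 40 °C) then gives 11 together with its C11 epimer F4; the two are separated by chromatography and F4 is discarded.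

Step 17. What may go wrong: Z to E isomerisation of the activated angelate (tiglate formation), or incomplete acylation of the two neopentylic hydroxyl groups. Fallback from 27 to 28: 27 is esterified with 2-[bis(2,2,2-trifluoroethoxy)phosphoryl]propanoic acid (DCC, DMAP, CH2Cl2), a small acid that cannot isomerise, to give the bis(phosphonopropionate) F5. A twofold Z-selective Horner–Wadsworth–Emmons olefination of the Still–Gennari type with acetaldehyde (KN(SiMe3)2, 18-crown-6, THF, −78 °C) then builds both (Z)-2-methylbut-2-enoates in place and gives 28.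

**Further compounds**

F1 | step 7 | tertiary allylic alcohol (neutral form of 13) | OC1(/C=C\OCC)[C@]2(C)C(C(OC)OC)[C@H]3[C@@H]2[C@H](C)OC(=O)[C@@]13C
F2 | step 7 | ring-opened 3-ethoxyacryloyl lactone (C11–H, either epimer) | CCO/C=C\C(=O)[C@]1(C)C(C(OC)OC)[C@H]2[C@@H]1[C@H](C)OC(=O)C2C
F3 | step 5 | (S)-but-3-en-2-yl (E)-2-ethenyl-6,6-dimethoxy-2,4-dimethyl-3-oxohex-4-enoate (both C2 epimers) | C=CC(C)(C(=O)/C(C)=C/C(OC)OC)C(=O)O[C@@H](C)C=C
F4 | step 5 | (3S,6S)-epimer of 11 | COC(OC)/C=C(\C)C(=O)[C@]1(C)C=C[C@H](C)OC1=O
F5 | step 17 | C1,C3-bis{2-[bis(2,2,2-trifluoroethoxy)phosphoryl]propanoate} of 27 | CC(C(=O)O[C@@H]1C[C@@H](OC(=O)C(C)P(=O)(OCC(F)(F)F)OCC(F)(F)F)[C@]2(C)[C@@H]3[C@@H]([C@H]2C(=O)C[C@H]3C)[C@@]1(C)COC(C)=O)P(=O)(OCC(F)(F)F)OCC(F)(F)F
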